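## Retrosynthetic overview

Prostanoid numbering is used (C1 ester carbon, ring C8–C12, C20 chain end). The two acetates and the exocyclic C7=C8 bond are cut last, by aldol condensation of a C8–C20 hydroxycyclopentenone with the (4R,5Z)-enal C1–C7.
The ring is cut at C9–C10 and C8–C12 at once, a formal [3+2]. A (Z)-β-iodoenone (C10–C20) meets tributyl(1-ethoxyvinyl)stannane (C8–C9) in a Stille coupling followed by acid-triggered 4π closure, all in one flask.
Enabling feature: the cyclopentenone C8–C12 is a cyclic tertiary aldol (C12–O is β to the C9 ketone through C8), and C9 and C12 are also bridged by the ring cis-alkene C10=C11. The ring is therefore the closed form of a U-shaped 1,4-dioxygenated pentadienyl cation C8–C9–C10–C11–C12, and closure of an oxygenated C8–C12 pentadienyl cation is also the presumed biosynthetic ring formation (allene oxide to preclavulone A).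
Fragments: the iodoenone comes from (3Z,6Z)-nona-3,6-dien-1-ol, which brings in both Z-alkenes. The enal comes from methyl succinyl chloride and a propargyl ether, with C4 set by asymmetric transfer hydrogenation and 5Z by semihydrogenation.
Ring order: there is only one ring, the cyclopentenone, formed in step 5.

Key step: step 5

The acid catalyst of step 5 is chosen as the enantiomer that favours (R)-10.

## Route

Step 1
Reactants: 1 (3Z,6Z)-nona-3,6-dien-1-ol
Product: 2 (3Z,6Z)-nona-3,6-dienal
Conditions: 2-iodoxybenzoic acid (IBX, 1.3 equiv), DMSO, 23 °C; used at once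
Reagents that add atoms: none
Why: IBX oxidation of a primary homoallylic alcohol is neutral enough to stop at the β,γ-unsaturated aldehyde without moving the 3Z double bond into conjugation, and no stereocentre is formed.

Step 2
Reactants: 2 (3Z,6Z)-nona-3,6-dienal; 3 ethynylmagnesium bromide
Product: 4 rac-(5Z,8Z)-undeca-5,8-dien-1-yn-3-ol
Conditions: THF, −78 to 0 °C; then H2O
Reagents that add atoms: ethynylmagnesium bromide (3), C#C[Mg]Br
Why: Grignard 1,2-addition of the acetylide to the aldehyde at low temperature should outrun enolisation, and the new carbinol centre is racemic and is erased in step 3.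

Step 3
Reactants: 4 rac-(5Z,8Z)-undeca-5,8-dien-1-yn-3-ol
Product: 5 (5Z,8Z)-undeca-5,8-dien-1-yn-3-one
Conditions: IBX (1.5 equiv), DMSO, 23 °C
Reagents that add atoms: none
Why: IBX oxidation of the propargylic alcohol gives the terminal ynone without base, so the doubly activated CH2 next to the ketone is not deprotonated and the skipped diene stays in place.

Step 4
Reactants: 5 (5Z,8Z)-undeca-5,8-dien-1-yn-3-one
Product: 6 (1Z,5Z,8Z)-1-iodoundeca-1,5,8-trien-3-one
Conditions: NaI (1.1 equiv), AcOH, 23 °C, dark
Reagents that add atoms: sodium iodide, [Na+].[I-]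
Why: hydroiodination of a terminal ynone is a conjugate addition of iodide followed by protonation of the allenol, a net anti addition that gives the (Z)-β-iodoenone under kinetic control.

Step 5
Reactants: 6 (1Z,5Z,8Z)-1-iodoundeca-1,5,8-trien-3-one; 7 tributyl(1-ethoxyvinyl)stannane
Product: 10 (4R)-4-hydroxy-4-[(2Z,5Z)-octa-2,5-dien-1-yl]cyclopent-2-en-1-one, via ethoxydienone 8 (not isolated), via ethoxycyclopentadienol 9 (not isolated)
Conditions: Pd2(dba)3 (2.5 mol %), AsPh3 (10 mol %), toluene, 23–40 °C, dark; then −20 °C, the appropriate enantiomer of 3,3'-bis(2,4,6-triisopropylphenyl)-1,1'-binaphthyl-2,2'-diyl N-triflylphosphoramide (10 mol %); then H2O, THF, 0 °C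
Reagents that add atoms: tributyl(1-ethoxyvinyl)stannane (7), CCCC[Sn](CCCC)(CCCC)C(=C)OCC; water, O
Why: Proposed new method: zerovalent palladium inserts into the C–I bond of 6 with retention and Stille transfer of the 1-ethoxyvinyl group makes C9–C10, giving the (3Z)-2-ethoxydienone 8, which reaches the U shape by one single-bond rotation; protonation of the C12 ketone by the chiral acid turns 8 into a 1-hydroxy-4-ethoxypentadienyl cation that closes C8–C12, loses a proton from C8 to give 9 (which frees the acid) and is hydrolysed to 10 when water is added. The closest known reaction types are the stereoretentive Stille coupling of (Z)-β-iodoenones and of 1-ethoxyvinylstannane, the Piancatelli rearrangement (the same 1,4-dioxygenated pentadienyl cation closing to a 4-hydroxycyclopentenone), its chiral-phosphoric-acid-catalysed aza variant and the N-triflylphosphoramide-catalysed Nazarov cyclisation; new are the convergent entry into the cation, the fully substituted terminus and the one-flask sequence. The single ring (cyclopentenone C8–C12) closes by a thermally allowed 4π conrotatory electrocyclisation, which read as an aldol addition is a 5-(enolendo)-exo-trig closure, and it copies the closure of the oxidopentadienyl cation presumed between the allene oxide and preclavulone A. The only new stereocentre, C12, is set by the sense of conrotation, which is controlled by the chiral phosphoramidate anion hydrogen-bonded to the C12–OH of the cation. The step needs Z geometry at C10=C11 (secured by the Z-iodide and the retentive coupling), C8 and not C13 as the nucleophilic terminus (secured by the regiodefined enol ether, since closure is run dry before water is added) and an intact skipped diene (secured by the absence of base).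

Step 6
Reactants: 10 (4R)-4-hydroxy-4-[(2Z,5Z)-octa-2,5-dien-1-yl]cyclopent-2-en-1-one
Product: 11 (4R)-4-[(2Z,5Z)-octa-2,5-dien-1-yl]-4-[(trimethylsilyl)oxy]cyclopent-2-en-1-one
Conditions: N-(trimethylsilyl)imidazole (1.5 equiv), CH2Cl2, 23 °C
Reagents that add atoms: N-(trimethylsilyl)imidazole, C[Si](C)(C)n1ccnc1
Why: silylation of the tertiary alcohol needs no acid or strong base, blocks retro-aldol opening (and so racemisation at C12) and makes the oxygen a poor leaving group for the enolate chemistry of step 13.

Step 7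
Reactants: 12 methyl 4-chloro-4-oxobutanoate; 13 tert-butyldimethyl(prop-2-yn-1-yloxy)silane
Product: 14 methyl 7-[(tert-butyldimethylsilyl)oxy]-4-oxohept-5-ynoate
Conditions: PdCl2(PPh3)2 (2 mol %), CuI (4 mol %), Et3N (1.2 equiv), THF, 23 °C
Reagents that add atoms: none
Why: the acyl Sonogashira coupling of an acid chloride with a terminal alkyne gives the ynone directly and tolerates the ester and the silyl ether.

Step 8
Reactants: 14 methyl 7-[(tert-butyldimethylsilyl)oxy]-4-oxohept-5-ynoate
Product: 15 methyl (4R)-7-[(tert-butyldimethylsilyl)oxy]-4-hydroxyhept-5-ynoate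
Conditions: Ru[(R,R)-TsDPEN](p-cymene) (16-electron amido complex, 1 mol %), iPrOH, 25 °C
Reagents that add atoms: none
Why: Noyori asymmetric transfer hydrogenation of ynones reduces only the C=O group, and with the (R,R)-ligand the alkynyl group takes the place of the aryl group in the six-membered hydride-transfer transition state, which should give the (4R)-propargylic alcohol.

Step 9
Reactants: 15 methyl (4R)-7-[(tert-butyldimethylsilyl)oxy]-4-hydroxyhept-5-ynoate
Product: 16 methyl (4R)-4-acetoxy-7-[(tert-butyldimethylsilyl)oxy]hept-5-ynoate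
Conditions: Ac2O, pyridine, DMAP (5 mol %), CH2Cl2, 0 °C
Reagents that add atoms: acetic anhydride, CC(=O)OC(C)=O
Why: DMAP-catalysed acetylation installs the C4 acetate of the target at once, before the γ-hydroxy ester can lactonise, and does not touch the stereocentre.

Step 10
Reactants: 16 methyl (4R)-4-acetoxy-7-[(tert-butyldimethylsilyl)oxy]hept-5-ynoate
Product: 17 methyl (4R,5Z)-4-acetoxy-7-[(tert-butyldimethylsilyl)oxy]hept-5-enoate
Conditions: H2 (1 atm), Pd/CaCO3 poisoned with Pb(OAc)2, quinoline, EtOAc, 23 °C
Reagents that add atoms: none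
Why: Lindlar semihydrogenation adds H2 syn to the alkyne and stops at the (5Z)-alkene.

Step 11
Reactants: 17 methyl (4R,5Z)-4-acetoxy-7-[(tert-butyldimethylsilyl)oxy]hept-5-enoate
Product: 18 methyl (4R,5Z)-4-acetoxy-7-hydroxyhept-5-enoate
Conditions: HF·pyridine, THF, 0 °C
Reagents that add atoms: none
Why: fluoride desilylation under slightly acidic conditions frees the primary allylic alcohol without acetate migration or ester cleavage.

Step 12
Reactants: 18 methyl (4R,5Z)-4-acetoxy-7-hydroxyhept-5-enoate
Product: 19 methyl (4R,5Z)-4-acetoxy-7-oxohept-5-enoate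
Conditions: TEMPO (10 mol %), PhI(OAc)2 (1.1 equiv), CH2Cl2, 23 °C, dark; used at once
Reagents that add atoms: none
Why: the oxoammonium (TEMPO/PhI(OAc)2) oxidation turns (Z)-allylic alcohols into (Z)-enals without base or nucleophilic amine, so the 5Z geometry should be kept.

Step 13
Reactants: 11 (4R)-4-[(2Z,5Z)-octa-2,5-dien-1-yl]-4-[(trimethylsilyl)oxy]cyclopent-2-en-1-one; 19 methyl (4R,5Z)-4-acetoxy-7-oxohept-5-enoate
Product: 21 methyl (4R,5Z)-4-acetoxy-7-hydroxy-7-{(2S)-2-hydroxy-2-[(2Z,5Z)-octa-2,5-dien-1-yl]-5-oxocyclopent-3-en-1-yl}hept-5-enoate (mixture of epimers at C7 and C8), via silyl aldol adduct 20 (not isolated)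
Conditions: LiN(iPr)2 (1.05 equiv), THF, −78 °C; 19, −78 °C; then 0.5 M HCl, THF, 0 °C
Reagents that add atoms: none
Why: kinetic deprotonation of the 4,4-disubstituted cyclopentenone can only occur at C8, the cross-conjugated lithium enolate undergoes aldol addition to the aldehyde faster than it attacks ester or acetate, the two new centres C7 and C8 form as a mixture that step 14 erases, and the acidic quench removes the trimethylsilyl group.

Step 14
Reactants: 21 methyl (4R,5Z)-4-acetoxy-7-hydroxy-7-{(2S)-2-hydroxy-2-[(2Z,5Z)-octa-2,5-dien-1-yl]-5-oxocyclopent-3-en-1-yl}hept-5-enoate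
Product: 24 17,18-dehydro-clavulone I, via C7 acetate 22 (not isolated), via C12 alcohol 23 (not isolated)
Conditions: Ac2O (excess), Et3N, DMAP (cat.), CH2Cl2, 0 to 23 °C
Reagents that add atoms: acetic anhydride, CC(=O)OC(C)=O
Why: DMAP-catalysed acetylation takes the secondary C7 alcohol first, the β-acetoxy ketone 22 loses acetic acid by E1cB elimination to the cross-conjugated dienone 23, whose preferred 7E geometry keeps C6 away from the C9 carbonyl oxygen and in the ring plane between the two out-of-plane substituents of C12, and the hindered C12 alcohol is then acetylated by the excess reagent without change at C4 or C12.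

## Compound list

1 | (3Z,6Z)-nona-3,6-dien-1-ol | CC/C=C\C/C=C\CCO | starting material
2 | (3Z,6Z)-nona-3,6-dienal | CC/C=C\C/C=C\CC=O | intermediate
3 | ethynylmagnesium bromide | C#C[Mg]Br | starting material
4 | rac-(5Z,8Z)-undeca-5,8-dien-1-yn-3-ol | CC/C=C\C/C=C\CC(O)C#C | intermediate
5 | (5Z,8Z)-undeca-5,8-dien-1-yn-3-one | CC/C=C\C/C=C\CC(=O)C#C | intermediate
6 | (1Z,5Z,8Z)-1-iodoundeca-1,5,8-trien-3-one | CC/C=C\C/C=C\CC(=O)/C=C\I | intermediate
7 | tributyl(1-ethoxyvinyl)stannane | CCCC[Sn](CCCC)(CCCC)C(=C)OCC | starting material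
8 | (3Z,7Z,10Z)-2-ethoxytrideca-1,3,7,10-tetraen-5-one | CC/C=C\C/C=C\CC(=O)/C=C\C(=C)OCC | intermediate
9 | (1S)-3-ethoxy-1-[(2Z,5Z)-octa-2,5-dien-1-yl]cyclopenta-2,4-dien-1-ol | CC/C=C\C/C=C\C[C@]1(O)C=CC(OCC)=C1 | intermediate
10 | (4R)-4-hydroxy-4-[(2Z,5Z)-octa-2,5-dien-1-yl]cyclopent-2-en-1-one | CC/C=C\C/C=C\C[C@]1(O)C=CC(=O)C1 | intermediate
11 | (4R)-4-[(2Z,5Z)-octa-2,5-dien-1-yl]-4-[(trimethylsilyl)oxy]cyclopent-2-en-1-one | CC/C=C\C/C=C\C[C@]1(O[Si](C)(C)C)C=CC(=O)C1 | intermediate
12 | methyl 4-chloro-4-oxobutanoate | COC(=O)CCC(=O)Cl | starting material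
13 | tert-butyldimethyl(prop-2-yn-1-yloxy)silane | C#CCO[Si](C)(C)C(C)(C)C | starting material
14 | methyl 7-[(tert-butyldimethylsilyl)oxy]-4-oxohept-5-ynoate | CC(C)(C)[Si](C)(C)OCC#CC(=O)CCC(=O)OC | intermediate
15 | methyl (4R)-7-[(tert-butyldimethylsilyl)oxy]-4-hydroxyhept-5-ynoate | CC(C)(C)[Si](C)(C)OCC#C[C@@H](CCC(=O)OC)O | intermediate
16 | methyl (4R)-4-acetoxy-7-[(tert-butyldimethylsilyl)oxy]hept-5-ynoate | CC(C)(C)[Si](C)(C)OCC#C[C@@H](CCC(=O)OC)OC(C)=O | intermediate
17 | methyl (4R,5Z)-4-acetoxy-7-[(tert-butyldimethylsilyl)oxy]hept-5-enoate | CC(C)(C)[Si](C)(C)OC/C=C\[C@@H](CCC(=O)OC)OC(C)=O | intermediate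
18 | methyl (4R,5Z)-4-acetoxy-7-hydroxyhept-5-enoate | OC/C=C\[C@@H](CCC(=O)OC)OC(C)=O | intermediate
19 | methyl (4R,5Z)-4-acetoxy-7-oxohept-5-enoate | O=C/C=C\[C@@H](CCC(=O)OC)OC(C)=O | intermediate
20 | silyl aldol adduct, the C12 trimethylsilyl ether of 21 (epimers at C7 and C8) | CC/C=C\C/C=C\C[C@]1(O[Si](C)(C)C)C=CC(=O)C1C(O)/C=C\[C@@H](CCC(=O)OC)OC(C)=O | intermediate
21 | methyl (4R,5Z)-4-acetoxy-7-hydroxy-7-{(2S)-2-hydroxy-2-[(2Z,5Z)-octa-2,5-dien-1-yl]-5-oxocyclopent-3-en-1-yl}hept-5-enoate (epimers at C7 and C8) | CC/C=C\C/C=C\C[C@]1(O)C=CC(=O)C1C(O)/C=C\[C@@H](CCC(=O)OC)OC(C)=O | intermediate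
22 | C7 acetate of 21 (epimers at C7 and C8) | CC/C=C\C/C=C\C[C@]1(O)C=CC(=O)C1C(OC(C)=O)/C=C\[C@@H](CCC(=O)OC)OC(C)=O | intermediate
23 | methyl (4R,5Z,7E)-4-acetoxy-7-{(2S)-2-hydroxy-2-[(2Z,5Z)-octa-2,5-dien-1-yl]-5-oxocyclopent-3-en-1-ylidene}hept-5-enoate | CC/C=C\C/C=C\C[C@]1(O)C=CC(=O)/C1=C/C=C\[C@@H](CCC(=O)OC)OC(C)=O | intermediate
24 | 17,18-dehydro-clavulone I, methyl (4R,5Z,7E)-4-acetoxy-7-{(2S)-2-acetoxy-2-[(2Z,5Z)-octa-2,5-dien-1-yl]-5-oxocyclopent-3-en-1-ylidene}hept-5-enoate | CC/C=C\C/C=C\C[C@]1(OC(C)=O)C=CC(=O)/C1=C/C=C\[C@@H](CCC(=O)OC)OC(C)=O | target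

## Step count

Total step count: 14.
Longest linear sequence: 8 steps (1–6, 13, 14). The enal branch (7–12, 13, 14) is equally long.

## Steps most likely to fail

**Step 5.** Three processes may go wrong:
- loss of the chiral acid to palladium, arsine or tin residues;
- low torquoselectivity at the fully substituted C12 terminus;
- diversion of 8 by oxa-6π closure, or by hydrolysis of the enol ether before ring closure, which would hand the nucleophilic role to C13.

The fallback uses known reaction types and replaces catalyst control by separation. It sets out from 6 and 7. The Stille coupling is run alone and 8 is isolated on triethylamine-washed silica. Compound 8 is then closed with one equivalent of BF3·OEt2 in CH2Cl2 at −78 °C, an intramolecular Mukaiyama-type aldol addition of an enol ether to a Lewis-acid-activated ketone. Aqueous work-up hydrolyses the product to racemic 4-hydroxy-4-[(2Z,5Z)-octa-2,5-dien-1-yl]cyclopent-2-en-1-one F1. Preparative HPLC on an amylose tris(3,5-dimethylphenylcarbamate) phase separates 10 from (4S)-4-hydroxy-4-[(2Z,5Z)-octa-2,5-dien-1-yl]cyclopent-2-en-1-one F2, which is set aside. The route is rejoined at 10.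

**Step 13.** The risks are Z-to-E isomerisation of the enal, acetate migration in the basic lithium aldolate, and retro-aldol loss of the adduct on warming. The fallback replaces the basic enolate by a neutral nucleophile. It sets out from 11, which with TMSOTf and Et3N in CH2Cl2 at 0 °C should give (5S)-5-[(2Z,5Z)-octa-2,5-dien-1-yl]-2,5-bis[(trimethylsilyl)oxy]cyclopenta-1,3-diene F3. A Mukaiyama aldol addition of F3 to 19 with BF3·OEt2 at −78 °C should give 20. The same dilute-acid treatment then gives 21, where the route is rejoined.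

**Step 14.** The risks are poor E/Z selectivity in the E1cB step, drift of the 5Z bond through reversible conjugate addition of DMAP, and retro-aldol opening of the free tertiary aldol before it is acetylated. The fallback separates the events and keeps C12 protected during the elimination. It sets out from 20, isolated after a neutral quench of step 13. MsCl and Et3N at −20 °C give the C7 methanesulfonate of 20 F4. DBU at −20 °C or neutral alumina eliminates F4 to the C12 trimethylsilyl ether of 23 F5, at which stage 7E and 7Z isomers can be separated. HF·pyridine then frees 23. Acetylation with Ac2O and catalytic Sc(OTf)3, a Lewis-acid acylation without nucleophilic amine, gives 24.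

## Further compounds

F1 | step 5 | racemic 4-hydroxy-4-[(2Z,5Z)-octa-2,5-dien-1-yl]cyclopent-2-en-1-one | CC/C=C\C/C=C\CC1(O)C=CC(=O)C1
F2 | step 5 | (4S)-4-hydroxy-4-[(2Z,5Z)-octa-2,5-dien-1-yl]cyclopent-2-en-1-one | CC/C=C\C/C=C\C[C@@]1(O)C=CC(=O)C1
F3 | step 13 | (5S)-5-[(2Z,5Z)-octa-2,5-dien-1-yl]-2,5-bis[(trimethylsilyl)oxy]cyclopenta-1,3-diene | CC/C=C\C/C=C\C[C@]1(O[Si](C)(C)C)C=CC(O[Si](C)(C)C)=C1
F4 | step 14 | C7 methanesulfonate of 20 | CC/C=C\C/C=C\C[C@]1(O[Si](C)(C)C)C=CC(=O)C1C(OS(C)(=O)=O)/C=C\[C@@H](CCC(=O)OC)OC(C)=O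
F5 | step 14 | C12 trimethylsilyl ether of 23 | CC/C=C\C/C=C\C[C@]1(O[Si](C)(C)C)C=CC(=O)/C1=C/C=C\[C@@H](CCC(=O)OC)OC(C)=O
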